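**Retrosynthetic overview**
1. Artonin C (20) comes from heptaacetate 19 by removal of seven acetates.
2. The cyclohexene of 19 comes from the donor–acceptor vinylcyclobutane 17 by a Lewis-acid ring expansion (stepwise 1,3-shift: C1–C4 broken, C3–C4 formed); this sets C3 and C4.
3. Cyclobutane 17 comes from an enantioselective radical-anion [2+2] of 2'-hydroxychalcone 12 (C4=C5) with the terminal alkene of dienyl chalcone 16 (C1=C6); this sets C5.
4. 12 and 16 come from one 3'-iodochalcone (9, and its acetate 13) by Suzuki coupling with alkenylboronates 11 and 15; 9 comes from aldol condensation of ketone 7 with aldehyde 4.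
5. 4 and 7 come from resorcinol. Ring order: arenes (bought), then cyclobutane, then cyclohexene.

Assumption: the cyclohexene carbons are labelled C1 (methyl-bearing) to C6 in the order of the target SMILES, and the same labels are kept for these atoms in the cyclobutane; in this labelling artonin C is (3S,4R,5S), with the C3 aryl cis and the C5 aryl trans to the C4 aroyl group.

**Step 1**
Reactants: 1 resorcinol
Product: 3 2,4-dihydroxybenzaldehyde, via (2,4-dihydroxybenzylidene)dimethyliminium chloride 2 (not isolated)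
Conditions: POCl3, DMF, MeCN, −15 °C to rt; then H2O, 50 °C
Reagents that add atoms: N,N-dimethylformamide, CN(C)C=O; water, O
Why: Vilsmeier–Haack formylation attacks the most activated unhindered carbon of resorcinol (para to one OH, ortho to the other) and the iminium salt 2 is hydrolysed on work-up.

**Step 2**
Reactants: 3 2,4-dihydroxybenzaldehyde
Product: 4 4-formyl-1,3-phenylene diacetate
Conditions: Ac2O (2.3 equiv), pyridine, CH2Cl2, 0 °C to rt
Reagents that add atoms: acetic anhydride, CC(=O)OC(C)=O
Why: Pyridine-mediated O-acetylation (esterification) of both phenols at low temperature, where Perkin-type coumarin formation does not compete.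

**Step 3**
Reactants: 1 resorcinol
Product: 5 1-(2,4-dihydroxyphenyl)ethanone
Conditions: AcOH, ZnCl2, 140 °C
Reagents that add atoms: acetic acid, CC(=O)O
Why: Nencki reaction (ZnCl2-mediated Friedel–Crafts C-acylation) of resorcinol gives the 4-acyl product, stabilised by the ortho-hydroxy ketone hydrogen bond.

**Step 4**
Reactants: 5 1-(2,4-dihydroxyphenyl)ethanone
Product: 6 1-(2,4-dihydroxy-3-iodophenyl)ethanone
Conditions: I2, KI, aq NH3, 0 °C to rt
Reagents that add atoms: iodine, II
Why: Electrophilic aromatic iodination under ammoniacal (phenoxide) conditions goes to the doubly ortho-activated carbon between the two oxygens, as in the 8-iodination of 7-hydroxycoumarins.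

**Step 5**
Reactants: 6 1-(2,4-dihydroxy-3-iodophenyl)ethanone
Product: 7 4-acetyl-3-hydroxy-2-iodophenyl acetate
Conditions: Ac2O (1.05 equiv), pyridine, CH2Cl2, −10 °C
Reagents that add atoms: acetic anhydride, CC(=O)OC(C)=O
Why: Selective O-acetylation (esterification): the 2-OH is hydrogen-bonded to the ketone and hindered, so one equivalent of Ac2O acylates only the 4-OH.

**Step 6**
Reactants: 7 4-acetyl-3-hydroxy-2-iodophenyl acetate; 4 4-formyl-1,3-phenylene diacetate
Product: 9 (E)-1-(4-acetoxy-2-hydroxy-3-iodophenyl)-3-(2,4-diacetoxyphenyl)prop-2-en-1-one, via difluoroboron chelate 8 (not isolated)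
Conditions: BF3·OEt2 (3 equiv), 1,4-dioxane, rt; then H2O/THF, 40 °C
Reagents that add atoms: none
Why: BF3-mediated Claisen–Schmidt (aldol) condensation runs through the enolisable difluoroboron chelate of the 2'-hydroxyacetophenone, tolerates the base-labile aryl acetates and gives the E-enone under thermodynamic control.

**Step 7**
Reactants: 10 3-methylbut-1-yne
Product: 11 (E)-4,4,5,5-tetramethyl-2-(3-methylbut-1-en-1-yl)-1,3,2-dioxaborolane
Conditions: pinacolborane (1.1 equiv), Cp2Zr(H)Cl (5 mol%), Et3N (10 mol%), neat, 60 °C, sealed tube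
Reagents that add atoms: pinacolborane, [H]B1OC(C)(C)C(C)(C)O1
Why: Zirconocene-hydride-catalysed syn-hydroboration of the terminal alkyne places boron on the terminal carbon and gives only the E-alkenylboronate.

**Step 8**
Reactants: 9 (E)-1-(4-acetoxy-2-hydroxy-3-iodophenyl)-3-(2,4-diacetoxyphenyl)prop-2-en-1-one; 11 (E)-4,4,5,5-tetramethyl-2-(3-methylbut-1-en-1-yl)-1,3,2-dioxaborolane
Product: 12 (E)-1-[4-acetoxy-2-hydroxy-3-((E)-3-methylbut-1-en-1-yl)phenyl]-3-(2,4-diacetoxyphenyl)prop-2-en-1-one
Conditions: Pd(dppf)Cl2 (5 mol%), K3PO4 (anhydrous), 1,4-dioxane, 60 °C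
Reagents that add atoms: none
Why: Suzuki–Miyaura coupling under anhydrous phosphate conditions keeps the aryl acetates and transfers the alkenyl group with retention of E geometry.

**Step 9**
Reactants: 9 (E)-1-(4-acetoxy-2-hydroxy-3-iodophenyl)-3-(2,4-diacetoxyphenyl)prop-2-en-1-one
Product: 13 (E)-1-(2,4-diacetoxy-3-iodophenyl)-3-(2,4-diacetoxyphenyl)prop-2-en-1-one
Conditions: Ac2O, Et3N, DMAP (10 mol%), CH2Cl2, rt
Reagents that add atoms: acetic anhydride, CC(=O)OC(C)=O
Why: DMAP-catalysed O-acetylation of the chelated 2'-OH removes the only Lewis-acid-chelating site of the future diene partner and avoids a free phenol next to the diene.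

**Step 10**
Reactants: 14 2-methylbut-1-en-3-yne
Product: 15 (E)-4,4,5,5-tetramethyl-2-(3-methylbuta-1,3-dien-1-yl)-1,3,2-dioxaborolane
Conditions: pinacolborane (1.1 equiv), Cp2Zr(H)Cl (5 mol%), Et3N (10 mol%), neat, 40 °C, sealed tube
Reagents that add atoms: pinacolborane, [H]B1OC(C)(C)C(C)(C)O1
Why: The same catalysed syn-hydroboration is chemoselective for the alkyne over the 1,1-disubstituted alkene and gives the E-dienylboronate.

**Step 11**
Reactants: 13 (E)-1-(2,4-diacetoxy-3-iodophenyl)-3-(2,4-diacetoxyphenyl)prop-2-en-1-one; 15 (E)-4,4,5,5-tetramethyl-2-(3-methylbuta-1,3-dien-1-yl)-1,3,2-dioxaborolane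
Product: 16 (E)-1-[2,4-diacetoxy-3-((E)-3-methylbuta-1,3-dien-1-yl)phenyl]-3-(2,4-diacetoxyphenyl)prop-2-en-1-one
Conditions: Pd(dppf)Cl2 (5 mol%), K3PO4 (anhydrous), 1,4-dioxane, 60 °C
Reagents that add atoms: none
Why: Suzuki–Miyaura coupling installs the E-configured 3-methylbuta-1,3-dienyl group with retention of alkene geometry under ester-tolerant conditions.

**Step 12**
Reactants: 12 (E)-1-[4-acetoxy-2-hydroxy-3-((E)-3-methylbut-1-en-1-yl)phenyl]-3-(2,4-diacetoxyphenyl)prop-2-en-1-one; 16 (E)-1-[2,4-diacetoxy-3-((E)-3-methylbuta-1,3-dien-1-yl)phenyl]-3-(2,4-diacetoxyphenyl)prop-2-en-1-one (1.5 equiv)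
Product: 17 (1S,4R,5S)-vinylcyclobutane (C1: CH3 and the E-arylvinyl group; C4: aroyl; C5: 2,4-diacetoxyphenyl; C6: CH2; aroyl trans to both neighbours)
Conditions: Ru(bpy)3(PF6)2 (2.5 mol%), Gd(OTf)3 (10 mol%), tBu-PyBox [2,6-bis(4-tert-butyl-4,5-dihydrooxazol-2-yl)pyridine] (15 mol%, the antipode that gives 5S), i-Pr2NEt (2 equiv), MeCN, blue LEDs, 0 °C, degassed
Reagents that add atoms: none
Why: Proposed new method: only 12 can chelate the Gd–PyBox Lewis acid (16 is fully acetylated), so the photoreduced ruthenium complex reduces it selectively to a radical anion whose β-carbon radical (C5) adds to the terminal CH2 (C6) of the s-trans diene, and the resulting transoid aryl-allyl radical can only close at C1 onto the enolate carbon C4 (4-exo radical–enolate coupling, then back electron transfer), which fixes the C5–C6/C4–C1 regiochemistry and lets the chiral Lewis acid set C5 (S; the sense of induction is checked in the first run), while C1/C4 epimers are carried on because both centres are erased in step 13; the closest known reaction type is the dual Lewis-acid/photoredox radical-anion [2+2] cycloaddition of aryl enones with Michael acceptors and the related radical-anion [3+2] of aryl cyclopropyl ketones with dienes.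

**Step 13**
Reactants: 17 (1S,4R,5S)-vinylcyclobutane
Product: 19 (3S,4R,5S)-cyclohexene heptaacetate, via ring-opened zwitterion 18 (not isolated)
Conditions: Sc(OTf)3 (10 mol%), CH2Cl2/MeCN (9:1), −40 to 0 °C
Reagents that add atoms: none
Why: Proposed new method: Sc(OTf)3 chelation of the 2'-hydroxyaryl ketone heterolyses the strained donor–acceptor C1–C4 bond to zwitterion 18 (chelated enolate plus tertiary aryl-allyl cation), which, when formed from the rotamer with C6 syn to C3, recloses at the benzylic terminus C3 through a chair-like compact ion pair (Ar at C5 equatorial so C4 ends trans to C5, cationic aryl under the chelate so C3 ends cis to C4), a stepwise non-pericyclic 1,3-shift ring expansion that leaves C5 untouched; the closest known reaction type is the acid-promoted vinylcyclobutane-to-cyclohexene rearrangement of 2-siloxy or otherwise cation-stabilised vinylcyclobutanes and the Lewis-acid ring opening of donor–acceptor cyclobutanes.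

**Step 14**
Reactants: 19 (3S,4R,5S)-cyclohexene heptaacetate
Product: 20 artonin C
Conditions: K2CO3, MeOH/THF, 0 °C to rt; aq NH4Cl work-up
Reagents that add atoms: none
Why: Base-mediated methanolysis (transesterification) of the seven aryl acetates at 0 °C, mild enough that the epimerisable C4 centre is expected to hold; no new stereocentre is formed.

**Compound list**
1 | resorcinol (benzene-1,3-diol) | Oc1cccc(O)c1 | starting material
2 | (2,4-dihydroxybenzylidene)dimethyliminium chloride | C[N+](C)=Cc1ccc(O)cc1O.[Cl-] | intermediate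
3 | 2,4-dihydroxybenzaldehyde | O=Cc1ccc(O)cc1O | intermediate
4 | 4-formyl-1,3-phenylene diacetate (2,4-diacetoxybenzaldehyde) | CC(=O)Oc1ccc(C=O)c(OC(C)=O)c1 | intermediate
5 | 1-(2,4-dihydroxyphenyl)ethanone | CC(=O)c1ccc(O)cc1O | intermediate
6 | 1-(2,4-dihydroxy-3-iodophenyl)ethanone | CC(=O)c1ccc(O)c(I)c1O | intermediate
7 | 4-acetyl-3-hydroxy-2-iodophenyl acetate | CC(=O)Oc1ccc(C(C)=O)c(O)c1I | intermediate
8 | difluoroboron chelate of 9 (BF2 bridging the 2'-O and the carbonyl O) | CC(=O)Oc1ccc(/C=C/C2=[O+][B-](F)(F)Oc3c2ccc(OC(C)=O)c3I)c(OC(C)=O)c1 | intermediate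
9 | (E)-1-(4-acetoxy-2-hydroxy-3-iodophenyl)-3-(2,4-diacetoxyphenyl)prop-2-en-1-one | CC(=O)Oc1ccc(/C=C/C(=O)c2ccc(OC(C)=O)c(I)c2O)c(OC(C)=O)c1 | intermediate
10 | 3-methylbut-1-yne | CC(C)C#C | starting material
11 | (E)-4,4,5,5-tetramethyl-2-(3-methylbut-1-en-1-yl)-1,3,2-dioxaborolane | CC(C)/C=C/B1OC(C)(C)C(C)(C)O1 | intermediate
12 | (E)-1-[4-acetoxy-2-hydroxy-3-((E)-3-methylbut-1-en-1-yl)phenyl]-3-(2,4-diacetoxyphenyl)prop-2-en-1-one | CC(C)/C=C/c1c(OC(C)=O)ccc(C(=O)/C=C/c2ccc(OC(C)=O)cc2OC(C)=O)c1O | intermediate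
13 | (E)-1-(2,4-diacetoxy-3-iodophenyl)-3-(2,4-diacetoxyphenyl)prop-2-en-1-one | CC(=O)Oc1ccc(/C=C/C(=O)c2ccc(OC(C)=O)c(I)c2OC(C)=O)c(OC(C)=O)c1 | intermediate
14 | 2-methylbut-1-en-3-yne | C=C(C)C#C | starting material
15 | (E)-4,4,5,5-tetramethyl-2-(3-methylbuta-1,3-dien-1-yl)-1,3,2-dioxaborolane | C=C(C)/C=C/B1OC(C)(C)C(C)(C)O1 | intermediate
16 | (E)-1-[2,4-diacetoxy-3-((E)-3-methylbuta-1,3-dien-1-yl)phenyl]-3-(2,4-diacetoxyphenyl)prop-2-en-1-one | C=C(C)/C=C/c1c(OC(C)=O)ccc(C(=O)/C=C/c2ccc(OC(C)=O)cc2OC(C)=O)c1OC(C)=O | intermediate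
17 | (1S,4R,5S)-cyclobutane: C1 carries CH3 and (E)-2-[2,6-diacetoxy-3-((E)-3-(2,4-diacetoxyphenyl)acryloyl)phenyl]ethenyl; C4 carries 4-acetoxy-2-hydroxy-3-((E)-3-methylbut-1-enyl)benzoyl; C5 carries 2,4-diacetoxyphenyl; C6 is CH2; aroyl trans to the C5 aryl and to the C1 alkenyl group | C[C@@]1(/C=C/c2c(OC(C)=O)ccc(C(=O)/C=C/c3ccc(OC(C)=O)cc3OC(C)=O)c2OC(C)=O)C[C@H](c2ccc(OC(C)=O)cc2OC(C)=O)[C@H]1C(=O)c1ccc(OC(C)=O)c(/C=C/C(C)C)c1O | intermediate
18 | ring-opened zwitterion: (Z)-enolate of the aryl ketone at C4, linked through C5 (S) and C6 to the (Z)-1-aryl-3-methylallyl cation C1–C3 | C/C(=C/[CH+]c2c(OC(C)=O)ccc(C(=O)/C=C/c3ccc(OC(C)=O)cc3OC(C)=O)c2OC(C)=O)C[C@H](c2ccc(OC(C)=O)cc2OC(C)=O)/C=C(\[O-])c1ccc(OC(C)=O)c(/C=C/C(C)C)c1O | intermediate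
19 | (3S,4R,5S)-heptaacetate of artonin C (every phenol acetylated except the 2-OH of the C4 aroyl ring); C3 aryl cis and C5 aryl trans to the C4 aroyl group | CC1=C[C@H](c2c(OC(C)=O)ccc(C(=O)/C=C/c3ccc(OC(C)=O)cc3OC(C)=O)c2OC(C)=O)[C@H](C(=O)c2ccc(OC(C)=O)c(/C=C/C(C)C)c2O)[C@@H](c2ccc(OC(C)=O)cc2OC(C)=O)C1 | intermediate
20 | artonin C: (3S,4R,5S)-1-methylcyclohex-1-ene with 2,6-dihydroxy-3-[(E)-3-(2,4-dihydroxyphenyl)acryloyl]phenyl at C3, 2,4-dihydroxy-3-[(E)-3-methylbut-1-enyl]benzoyl at C4 and 2,4-dihydroxyphenyl at C5 | CC1=C[C@H](c2c(O)ccc(C(=O)/C=C/c3ccc(O)cc3O)c2O)[C@H](C(=O)c2ccc(O)c(/C=C/C(C)C)c2O)[C@@H](c2ccc(O)cc2O)C1 | target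

**Totals**
Total steps: 14. Longest linear sequence: 9 steps (3, 4, 5, 6, 9, 11, 12, 13, 14).

**Three steps most likely to fail**

Step 12 (proposed new step). The chalcone radical anion may dimerise reductively, the four-membered radical–enolate closure may be slow, and direct triplet sensitisation of the bound chalcone would give the regioisomeric cyclobutane; the enantioselectivity is untested. Fallback with known chemistry: set out from 12 and 16 and join them by the established chiral-borate-promoted asymmetric Diels–Alder reaction of 2'-hydroxychalcones with aryl dienes (B(OPh)3, VANOL [3,3'-diphenyl-2,2'-binaphthalene-1,1'-diol] as the antipode that furnishes (3S,4R,5S)-19, PhCF3, rt), which gives the endo adduct and so comes back to the route at 19. This fallback makes no new compound (F0).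

Step 13 (proposed new step). The zwitterion may fragment by retro-Michael cleavage and erode the ee, close on the other face to give the exo isomer, or simply return to the cyclobutane. Fallback with known chemistry and a different mechanism: set out from 17 and run the thermal vinylcyclobutane-to-cyclohexene rearrangement (degassed o-xylene, BHT, 140 °C), in which homolysis of the same C1–C4 bond and recombination at C3 leave C5 untouched; it comes back to the route at 19. This fallback makes no new compound (F0).

Step 4. Iodination may go to C5 or twice. Fallback: set out from 1 and iodinate first (I2, NaHCO3, H2O, 0 °C), where the position between the two hydroxyls is the only doubly ortho-activated one, to give 2-iodoresorcinol F1. Then carry out a Houben–Hoesch acylation with acetonitrile (ZnCl2, HCl gas, Et2O, 0 °C) to the ketiminium chloride F2, which is hydrolysed in warm water; the sequence comes back to the route at 6.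

**Further compounds**
F0 | step 12 | none | none
F0 | step 13 | none | none
F1 | step 4 | 2-iodobenzene-1,3-diol (2-iodoresorcinol) | Oc1cccc(O)c1I
F2 | step 4 | 1-(2,4-dihydroxy-3-iodophenyl)ethan-1-iminium chloride | CC(=[NH2+])c1ccc(O)c(I)c1O.[Cl-]
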